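**Retrosynthetic overview**
1. The last bond made is C11=C12 (carotenoid numbering): a Wittig reaction joins the C15 cyclopentyl-dienyl phosphonium salt 14 to the C25 aldehyde 12'-apo-ψ-caroten-12'-al 21, itself made from pseudoionone and the C10 trienedial.
2. Salt 14 comes from ring aldehyde 9 (C7 = CHO) by a C5 Horner–Wadsworth–Emmons extension; 9 comes from bicyclic β-lactone 7 by reduction and re-oxidation.
3. The cyclopentane, the only ring of the target, is made in one step as 7 by a carbene-catalysed [3+2] annulation. Dienal 3 supplies C2, C6, C7 and the isopropenyl group; methyl vinyl ketone supplies C3, C4, C5 and the C5 methyl. The step forms C2–C3 (homoenolate Michael addition) and C5–C6 (aldol), and closes a temporary oxetanone ring that step 3 opens again.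
4. Enabling feature: in the cyclopentane both the carbinol carbon C5 and the isopropenyl-bearing C2 are β to the exocyclic C7, and the C5–O and C6–C7 bonds are cis. With C7 at the acyl level, C2/C6 are the β/α carbons of one enal, C3–C4–C5(CH3)=O is a vinyl ketone, and the cis O/C7 pair can close the β-lactone that releases the catalyst.

Key step: step 2

Assumption: the (5aS,10bR) antipode of the aminoindanol-derived N-mesityl triazolium catalyst is taken as the one that bonds the Si face of C3 of dienal 3 (if the sense is opposite, its commercial mirror image is used and nothing else changes), and pseudoionone is used as its (3E,5E) isomer.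

**Route**

Step 1
Reactants: 1 methacrolein; 2 (triphenylphosphoranylidene)acetaldehyde
Product: 3 (2E)-4-methylpenta-2,4-dienal
Conditions: 1 (3 equiv), toluene, 60 °C, sealed vessel; distillation
Reagents that add atoms: (triphenylphosphoranylidene)acetaldehyde (2), O=CC=P(c1ccccc1)(c1ccccc1)c1ccccc1
Why: Wittig olefination with a formyl-stabilised ylide should give the E-enal, and the excess of volatile aldehyde suppresses a second homologation.

Step 2
Reactants: 3 (2E)-4-methylpenta-2,4-dienal; 4 methyl vinyl ketone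
Product: 7 (1R,2S,5S)-5-methyl-2-(prop-1-en-2-yl)-6-oxabicyclo[3.2.0]heptan-7-one, via azolium enolate 5 (not isolated), via acyl azolium alkoxide 6 (not isolated)
Conditions: (5aS,10bR)-2-mesityl-5a,10b-dihydro-4H,6H-indeno[2,1-b][1,2,4]triazolo[4,3-d][1,4]oxazin-2-ium chloride (10 mol %), DBU (20 mol %), 4 (3 equiv), 4 Å MS, ClCH2CH2Cl, 0 °C to rt, 3 added slowly by syringe pump
Reagents that add atoms: methyl vinyl ketone (4), C=CC(C)=O
Why: Proposed new method: the carbene adds to the aldehyde of 3 to give the extended Breslow intermediate, whose β-carbon (C2) adds as a homoenolate to the CH2 terminus of 4 (first bond, C2–C3); after proton transfer the azolium enolate 5 attacks the methyl ketone (second bond, C5–C6), and alkoxide 6 acylates the azolium to give 7 and free carbene. The closest known reaction type is the carbene-catalysed homoenolate annulation of enals with chalcones and 4-oxoenoates to cyclopentane-fused β-lactones; the new elements are a β-unsubstituted alkyl vinyl ketone as partner and retention of the lactone, which should not lose CO2 at or below rt because its C–O carbon carries only alkyl groups. The cyclopentane closes by a 5-(enolexo)-exo-trig aldol and the oxetanone by a 4-exo-trig acyl transfer. The isopropenyl-bearing centre is set by the chiral triazolylidene (Si-face bonding at C3 of 3), the ring-fusion CH by the substrate (the acyl azolium takes the face anti to the isopropenyl group), and the carbinol carbon by the lactonisation, since only the aldolate with O cis to the acyl group can close the four-membered ring and turn the catalyst over while the aldol remains reversible. The step needs β (d3) reactivity of the dienal, not acyl-anion (Stetter or benzoin) or δ reactivity, and cross- rather than self-annulation. N-Mesityl triazolylidenes with an amidine base are homoenolate-selective, 2,4-dienals normally react at the β-carbon, and the unhindered, highly electrophilic 4 in excess with slow addition of 3 should outcompete enal dimerisation.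

Step 3
Reactants: 7 (1R,2S,5S)-5-methyl-2-(prop-1-en-2-yl)-6-oxabicyclo[3.2.0]heptan-7-one
Product: 8 (1S,2S,3S)-2-(hydroxymethyl)-1-methyl-3-(prop-1-en-2-yl)cyclopentan-1-ol
Conditions: LiAlH4, Et2O, 0 °C; aqueous work-up
Reagents that add atoms: none
Why: Hydride reduction of the β-lactone with acyl–oxygen cleavage (ester reduction) opens the temporary four-membered ring to the 1,3-diol without touching a stereocentre or the 1,1-disubstituted alkene.

Step 4
Reactants: 8 (1S,2S,3S)-2-(hydroxymethyl)-1-methyl-3-(prop-1-en-2-yl)cyclopentan-1-ol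
Product: 9 (1R,2S,5S)-2-hydroxy-2-methyl-5-(prop-1-en-2-yl)cyclopentane-1-carbaldehyde
Conditions: TEMPO (10 mol %), PhI(OAc)2 (1.1 equiv), CH2Cl2, rt
Reagents that add atoms: none
Why: The TEMPO/oxoammonium oxidation converts only the primary alcohol (the tertiary one cannot be oxidised), and the base-free medium protects the β-hydroxy aldehyde from retro-aldol cleavage and epimerisation.

Step 5
Reactants: 9 (1R,2S,5S)-2-hydroxy-2-methyl-5-(prop-1-en-2-yl)cyclopentane-1-carbaldehyde; 10 triethyl 3-methyl-4-phosphonocrotonate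
Product: 11 ethyl (2E,4E)-5-[(1R,2S,5S)-2-hydroxy-2-methyl-5-(prop-1-en-2-yl)cyclopentyl]-3-methylpenta-2,4-dienoate
Conditions: 10 (1.5 equiv), LiHMDS (1.45 equiv), THF, −78 °C; then 9, −78 to 0 °C
Reagents that add atoms: triethyl 3-methyl-4-phosphonocrotonate (10), CCOC(=O)/C=C(C)/CP(=O)(OCC)OCC
Why: Horner–Wadsworth–Emmons olefination with the vinylogous phosphonate should give the (E)-C7=C8 bond; the phosphonate anion is too weak a base to deprotonate the tertiary alcohol, the α-centre already has its preferred configuration (trans to both neighbouring carbon substituents), and minor 2Z ester is removed by chromatography.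

Step 6
Reactants: 11 ethyl (2E,4E)-5-[(1R,2S,5S)-2-hydroxy-2-methyl-5-(prop-1-en-2-yl)cyclopentyl]-3-methylpenta-2,4-dienoate
Product: 12 (2E,4E)-5-[(1R,2S,5S)-2-hydroxy-2-methyl-5-(prop-1-en-2-yl)cyclopentyl]-3-methylpenta-2,4-dien-1-ol
Conditions: DIBAL-H (3.5 equiv), CH2Cl2, −78 to 0 °C; Rochelle salt work-up
Reagents that add atoms: none
Why: DIBAL-H reduces the conjugated ester in 1,2-fashion to the allylic alcohol and leaves the C=C bonds and stereocentres untouched.

Step 7
Reactants: 12 (2E,4E)-5-[(1R,2S,5S)-2-hydroxy-2-methyl-5-(prop-1-en-2-yl)cyclopentyl]-3-methylpenta-2,4-dien-1-ol; 13 triphenylphosphine hydrobromide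
Product: 14 [(2E,4E)-5-[(1R,2S,5S)-2-hydroxy-2-methyl-5-(prop-1-en-2-yl)cyclopentyl]-3-methylpenta-2,4-dien-1-yl]triphenylphosphonium bromide
Conditions: 13 (1.05 equiv), MeOH, rt, dark; trituration with Et2O
Reagents that add atoms: triphenylphosphine hydrobromide (13), [Br-].c1ccc(cc1)[PH+](c1ccccc1)c1ccccc1
Why: Phosphonium salt formation from an allylic alcohol with PPh3·HBr (the standard carotenoid C15-salt method) replaces the protonated dienylic hydroxyl by PPh3 at the primary terminus, while the tertiary, non-allylic hydroxyl should not ionise at rt.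

Step 8
Reactants: 15 (3E,5E)-pseudoionone; 16 vinylmagnesium bromide
Product: 17 (4E,6E)-3,7,11-trimethyldodeca-1,4,6,10-tetraen-3-ol (racemic)
Conditions: 16 (1.2 equiv), THF, −20 to 0 °C; aq NH4Cl
Reagents that add atoms: vinylmagnesium bromide (16), C=C[Mg]Br
Why: The vinyl Grignard reagent adds 1,2 to the dienone carbonyl; the new carbinol centre is racemic and is destroyed in step 9.

Step 9
Reactants: 17 (4E,6E)-3,7,11-trimethyldodeca-1,4,6,10-tetraen-3-ol; 13 triphenylphosphine hydrobromide
Product: 18 [(2E,4E,6E)-3,7,11-trimethyldodeca-2,4,6,10-tetraen-1-yl]triphenylphosphonium bromide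
Conditions: 13 (1.05 equiv), MeOH, rt; crystallisation
Reagents that add atoms: triphenylphosphine hydrobromide (13), [Br-].c1ccc(cc1)[PH+](c1ccccc1)c1ccccc1
Why: PPh3·HBr ionises the tertiary bis-allylic alcohol and PPh3 captures the delocalised cation at its primary terminus (allylic transposition) to give the conjugated trienyl salt, whose 2E isomer is purified by crystallisation.

Step 10
Reactants: 18 [(2E,4E,6E)-3,7,11-trimethyldodeca-2,4,6,10-tetraen-1-yl]triphenylphosphonium bromide; 19 (2E,4E,6E)-2,7-dimethylocta-2,4,6-trienedial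
Product: 21 all-E 12'-apo-ψ-caroten-12'-al, via 11'Z isomer 20 (not isolated)
Conditions: 19 (3 equiv), NaOMe, MeOH–CH2Cl2, 0 °C to rt; then heptane, 80 °C, dark, Ar; excess 19 recovered
Reagents that add atoms: (2E,4E,6E)-2,7-dimethylocta-2,4,6-trienedial (19), O=C/C(C)=C/C=C/C=C(\C)C=O
Why: Wittig olefination of the semi-stabilised ylide with one aldehyde of the symmetrical dial, used in excess to favour mono-olefination, forms C11'=C12'; the sterically hindered 11'Z isomer formed alongside should equilibrate thermally to the all-E aldehyde.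

Step 11
Reactants: 14 [(2E,4E)-5-[(1R,2S,5S)-2-hydroxy-2-methyl-5-(prop-1-en-2-yl)cyclopentyl]-3-methylpenta-2,4-dien-1-yl]triphenylphosphonium bromide; 21 all-E 12'-apo-ψ-caroten-12'-al
Product: 23 CNP0222499.1 (the target), via 11Z isomer 22 (not isolated)
Conditions: 14 (1.2 equiv), NaOMe, MeOH–CH2Cl2, 0 °C to rt, dark, Ar; then heptane, 80 °C; crystallisation
Reagents that add atoms: none
Why: Wittig olefination forms C11=C12 with the free tertiary hydroxyl tolerated by methoxide, and the sterically hindered 11Z isomer should isomerise on heating to the all-E polyene without touching the three ring stereocentres.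

**Compound list**
1 | methacrolein (2-methylprop-2-enal) | C=C(C)C=O | starting material
2 | (triphenylphosphoranylidene)acetaldehyde | O=CC=P(c1ccccc1)(c1ccccc1)c1ccccc1 | starting material
3 | (2E)-4-methylpenta-2,4-dienal | C=C(C)/C=C/C=O | intermediate
4 | methyl vinyl ketone (but-3-en-2-one) | C=CC(C)=O | starting material
5 | azolium enolate: zwitterionic Michael adduct of the catalyst-bound dienal with 4, drawn as the Z-enolate, (S) at the isopropenyl-bearing carbon | C=C(C)[C@H](/C=C(\[O-])c1n2[C@@H]3c4ccccc4C[C@@H]3OCc2n[n+]1-c1c(C)cc(C)cc1C)CCC(C)=O | intermediate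
6 | acyl azolium alkoxide: zwitterionic aldolate with the cyclopentane closed, O cis to the acyl group and isopropenyl trans to it | C=C(C)[C@H]1CC[C@](C)([O-])[C@@H]1C(=O)c1n2[C@@H]3c4ccccc4C[C@@H]3OCc2n[n+]1-c1c(C)cc(C)cc1C | intermediate
7 | (1R,2S,5S)-5-methyl-2-(prop-1-en-2-yl)-6-oxabicyclo[3.2.0]heptan-7-one (cis-fused β-lactone, isopropenyl trans to the lactone carbonyl) | C=C(C)[C@H]1CC[C@]2(C)OC(=O)[C@H]12 | intermediate
8 | (1S,2S,3S)-2-(hydroxymethyl)-1-methyl-3-(prop-1-en-2-yl)cyclopentan-1-ol | C=C(C)[C@H]1CC[C@](C)(O)[C@@H]1CO | intermediate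
9 | (1R,2S,5S)-2-hydroxy-2-methyl-5-(prop-1-en-2-yl)cyclopentane-1-carbaldehyde | C=C(C)[C@H]1CC[C@](C)(O)[C@@H]1C=O | intermediate
10 | triethyl 3-methyl-4-phosphonocrotonate (ethyl 4-(diethoxyphosphoryl)-3-methylbut-2-enoate, drawn E; sold as an E/Z mixture) | CCOC(=O)/C=C(C)/CP(=O)(OCC)OCC | starting material
11 | ethyl (2E,4E)-5-[(1R,2S,5S)-2-hydroxy-2-methyl-5-(prop-1-en-2-yl)cyclopentyl]-3-methylpenta-2,4-dienoate | C=C(C)[C@H]1CC[C@](C)(O)[C@@H]1/C=C/C(C)=C/C(=O)OCC | intermediate
12 | (2E,4E)-5-[(1R,2S,5S)-2-hydroxy-2-methyl-5-(prop-1-en-2-yl)cyclopentyl]-3-methylpenta-2,4-dien-1-ol | C=C(C)[C@H]1CC[C@](C)(O)[C@@H]1/C=C/C(C)=C/CO | intermediate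
13 | triphenylphosphine hydrobromide | [Br-].c1ccc(cc1)[PH+](c1ccccc1)c1ccccc1 | starting material
14 | [(2E,4E)-5-[(1R,2S,5S)-2-hydroxy-2-methyl-5-(prop-1-en-2-yl)cyclopentyl]-3-methylpenta-2,4-dien-1-yl]triphenylphosphonium bromide | C=C(C)[C@H]1CC[C@](C)(O)[C@@H]1/C=C/C(C)=C/C[P+](c1ccccc1)(c1ccccc1)c1ccccc1.[Br-] | intermediate
15 | (3E,5E)-pseudoionone ((3E,5E)-6,10-dimethylundeca-3,5,9-trien-2-one) | CC(=O)/C=C/C=C(\C)CCC=C(C)C | starting material
16 | vinylmagnesium bromide | C=C[Mg]Br | starting material
17 | (4E,6E)-3,7,11-trimethyldodeca-1,4,6,10-tetraen-3-ol (racemic) | C=CC(C)(O)/C=C/C=C(\C)CCC=C(C)C | intermediate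
18 | [(2E,4E,6E)-3,7,11-trimethyldodeca-2,4,6,10-tetraen-1-yl]triphenylphosphonium bromide | CC(C)=CCC/C(C)=C/C=C/C(C)=C/C[P+](c1ccccc1)(c1ccccc1)c1ccccc1.[Br-] | intermediate
19 | (2E,4E,6E)-2,7-dimethylocta-2,4,6-trienedial | O=C/C(C)=C/C=C/C=C(\C)C=O | starting material
20 | 11'Z isomer of 12'-apo-ψ-caroten-12'-al | O=C/C(C)=C/C=C/C=C(C)/C=C\C=C(C)\C=C\C=C(/C)CCC=C(C)C | intermediate
21 | all-E 12'-apo-ψ-caroten-12'-al (C25 aldehyde) | O=C/C(C)=C/C=C/C=C(C)/C=C/C=C(C)/C=C/C=C(\C)CCC=C(C)C | intermediate
22 | 11Z isomer of the target | C=C(C)[C@H]1CC[C@](C)(O)[C@@H]1/C=C/C(C)=C/C=C\C(C)=C\C=C\C=C(C)\C=C\C=C(C)\C=C\C=C(/C)CCC=C(C)C | intermediate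
23 | CNP0222499.1: (1S,2R,3S)-1-methyl-3-(prop-1-en-2-yl)cyclopentan-1-ol carrying the all-E C31 polyene chain at C2 | C=C(C)[C@H]1CC[C@](C)(O)[C@@H]1/C=C/C(C)=C/C=C/C(C)=C/C=C/C=C(C)/C=C/C=C(C)/C=C/C=C(\C)CCC=C(C)C | target

**Step count**
Total: 11 steps. Longest linear sequence: 8 steps (steps 1–7, then 11); the C25 branch is steps 8–10.

**Steps most likely to fail**

Step 2 (Proposed new method). The carbene may be diverted into acyl-anion (Stetter-type) addition, carbene-initiated oligomerisation of the vinyl ketone, self-annulation of the enal or attack through the δ-carbon, and the enantiofacial selectivity may be low. The fallback uses known chemistry with a chiral-pool terpene. It does not branch from an intermediate of the route: it replaces compounds 1–6, sets out from commercial (S)-(−)-limonene F1, and returns at lactone 7. The ring alkene of F1 is epoxidised (mCPBA, CH2Cl2, 0 °C) to (4S)-limonene 1,2-oxide F2 (cis/trans mixture), which periodic acid (H5IO6, THF–H2O) cleaves to (3S)-6-oxo-3-(prop-1-en-2-yl)heptanal F3. Chlorite oxidation (NaClO2, NaH2PO4, 2-methyl-2-butene) gives (3S)-6-oxo-3-(prop-1-en-2-yl)heptanoic acid F4. A nucleophile-catalysed aldol-lactonisation of the keto acid (TsCl, iPr2NEt, LiCl, 4-pyrrolidinopyridine or a chiral isothiourea, CH2Cl2, rt) should then close 7, with the limonene-derived centre directing the acyl group trans to the isopropenyl group.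

Step 5. The unprotected β-hydroxy aldehyde may undergo base-induced retro-aldol ring opening, β-elimination of water or epimerisation at the α-carbon before olefination. The fallback sets out from lactone 7 and returns at ester 11, and never exposes a free β-hydroxy aldehyde to base. The lactone is opened with Me(MeO)NH·HCl/Me2AlCl to (1R,2S,5S)-2-hydroxy-N-methoxy-N,2-dimethyl-5-(prop-1-en-2-yl)cyclopentane-1-carboxamide F5, which is silylated (TESOTf, 2,6-lutidine) to the triethylsilyl ether F6. DIBAL-H at −78 °C gives the silyl-protected aldehyde F7, olefination with phosphonate 10 as in step 5 gives the silyl-protected dienoate F8, and TBAF in THF removes the silyl group to give 11.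

Step 7. Under HBr the tertiary alcohol may ionise and dehydrate, the dienyl cation may be captured intramolecularly by the hydroxyl, or the C9=C10 geometry may scramble. The fallback reverses the polarity of the final coupling so that the cyclopentane fragment never meets acid. It sets out from dienol 12 and aldehyde 21 and returns at target 23 (through 22). Dienol 12 is oxidised with MnO2 (CH2Cl2) to (2E,4E)-5-[(1R,2S,5S)-2-hydroxy-2-methyl-5-(prop-1-en-2-yl)cyclopentyl]-3-methylpenta-2,4-dienal F9. Aldehyde 21 is reduced (NaBH4, MeOH–THF) to 12'-apo-ψ-caroten-12'-ol F10 and converted with PPh3·HBr into the C25 triphenylphosphonium bromide F11. Wittig reaction of F9 with F11 (NaOMe, MeOH–CH2Cl2, then heat) forms the same C11=C12 bond.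

**Further compounds**
F1 | step 2 | (S)-(−)-limonene (commercial starting material of the fallback) | CC1=CC[C@H](CC1)C(=C)C
F2 | step 2 | (4S)-limonene 1,2-oxide (cis/trans mixture) | CC12OC1C[C@H](CC2)C(=C)C
F3 | step 2 | (3S)-6-oxo-3-(prop-1-en-2-yl)heptanal | C=C(C)[C@H](CC=O)CCC(C)=O
F4 | step 2 | (3S)-6-oxo-3-(prop-1-en-2-yl)heptanoic acid | C=C(C)[C@H](CC(=O)O)CCC(C)=O
F5 | step 5 | (1R,2S,5S)-2-hydroxy-N-methoxy-N,2-dimethyl-5-(prop-1-en-2-yl)cyclopentane-1-carboxamide | C=C(C)[C@H]1CC[C@](C)(O)[C@@H]1C(=O)N(C)OC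
F6 | step 5 | triethylsilyl ether of F5 | C=C(C)[C@H]1CC[C@](C)(O[Si](CC)(CC)CC)[C@@H]1C(=O)N(C)OC
F7 | step 5 | (1R,2S,5S)-2-methyl-5-(prop-1-en-2-yl)-2-(triethylsilyloxy)cyclopentane-1-carbaldehyde | C=C(C)[C@H]1CC[C@](C)(O[Si](CC)(CC)CC)[C@@H]1C=O
F8 | step 5 | triethylsilyl ether of ester 11 | C=C(C)[C@H]1CC[C@](C)(O[Si](CC)(CC)CC)[C@@H]1/C=C/C(C)=C/C(=O)OCC
F9 | step 7 | (2E,4E)-5-[(1R,2S,5S)-2-hydroxy-2-methyl-5-(prop-1-en-2-yl)cyclopentyl]-3-methylpenta-2,4-dienal | C=C(C)[C@H]1CC[C@](C)(O)[C@@H]1/C=C/C(C)=C/C=O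
F10 | step 7 | all-E 12'-apo-ψ-caroten-12'-ol | OC/C(C)=C/C=C/C=C(C)/C=C/C=C(C)/C=C/C=C(\C)CCC=C(C)C
F11 | step 7 | (all-E 12'-apo-ψ-caroten-12'-yl)triphenylphosphonium bromide | [Br-].c1ccccc1[P+](c1ccccc1)(c1ccccc1)C/C(C)=C/C=C/C=C(C)/C=C/C=C(C)/C=C/C=C(\C)CCC=C(C)C
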